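Slowness is the first thing to question here: target creeps upward in the winter run, yet in the summer run it turns back.

| flask | substrate | coupling partner | free catalyst | target | time |
|---|---|---|---|---|---|
| winter | 80.0 mM | 160 mM | 4.00 mM |  |  |
| summer | 32.0 mM | 112 mM | 4.00 mM |  |  |
| autumn | 80.0 mM | 160 mM | 2.00 mM |  |  |
| spring | 80.0 mM | 160 mM | 4.00 mM | 80.0 mM | 22 min |

- winter run (time / min: [target] / mM): 3.7: 12.8; 7.3: 19.0; 11: 24.9; 15: 30.7; 18: 32.9; 22: 37.4
- summer run (time / min: [target] / mM): 3.7: 9.1; 7.3: 15.5; 11: 18.8; 15: 18.5; 18: 17.0; 22: 15.2
- autumn run (time / min: [target] / mM): 3.7: 6.0; 7.3: 10.7; 11: 12.4; 15: 14.9; 18: 17.0; 22: 17.4

(scatter of a reading: 0.6 mM)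

- the power of [free catalyst] that the first rate follows, about the charge of the winter run; measure it at two percent of substrate made into target
- target in the spring run at 22 min, as a share of the substrate charged
- which of these the readings show (the catalyst wakes slowly / an uncatalysed path runs beside / the second partner is lost by itself / the product binds the substrate / the product reacts on with the second partner)

- Overall: substrate + coupling partner -> target, with free catalyst as catalyst.
- Constant volume, constant temperature.
- Readings of a species count what is bound in complexes too.
- "The second partner" is coupling partner.
- An order is taken over about fifteen percent of the charge, up and down.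
- A share of target counts the target that was charged too.

What does the turn in the summer run say? Target is consumed: it reads 18.8 mM at 11 min and 15.2 mM at 22 min, so I take it that target reacts on with the coupling partner.

And the catalyst? The first autumn and winter readings, taken as early chords, give a power of 1.09, so I say first order.

How fast is target made? The first winter reading gives a pace per [coupling partner] of 0.0216 min⁻¹, and the first summer reading gives 0.0220 min⁻¹, nearly the same, although the substrate charges differ by a factor of 2.50.

But isn't the summer tail still being fed? That is the weak spot. At its early pace, the summer substrate, the limiting reagent there, lasts 13.0 min, shorter than the 15 min where the tail begins, so I read the tail as loss, knowing that any feed left makes my constant low. Target falls by 0.0281 min⁻¹ as a fraction. If the substrate has turned completely and each lost target took one more partner, [coupling partner] there is about 64.9 mM. The loss constant is then 0.433 M⁻¹ min⁻¹.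

So what carries over? The holding level, the level of target at which making and loss per minute are equal, a quasi-steady level: 50.0 mM. While the pace per partner holds, [coupling partner] stands in both terms and cancels.

And the spring run? Its charged target of 80.0 mM stands above that level, so target must fall toward it. Taking [coupling partner] to shrink by 0.0562 min⁻¹ as a fraction, my target at 22 min is then 62.5 mM, or 78.1 %.

The forecast says 84 %, above mine, with order 1 and the product reacts on with the second partner, on the ground that “Target is therefore being consumed”.

The flask gives 82.8 % for the spring run at 22 min, with order 0.95 and the product reacts on with the second partner.

free catalyst + substrate → catalyst-substrate complex (119.4 M⁻¹ min⁻¹); catalyst-substrate complex + coupling partner → loaded catalyst (31.92 M⁻¹ min⁻¹); loaded catalyst → target + free catalyst (1.446 min⁻¹); target + coupling partner → side product (0.7140 M⁻¹ min⁻¹) A fit with the main steps alone put that run at 152 %, above the flask. Spring target, at 66.3 mM, has come down from 80.0 mM and stands above the holding level of 50.0 mM. The winter run lies on the other side of that level, below it, and there target climbs from 32.9 mM at 18 min to 37.4 mM at 22 min.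

Readings and results are calculated on assumed constants, noise included.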